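**Plan**
- Retrosynthesis: the three MOM ethers come off last. Ring C is then cut twice, at C4–C4a and at O1–C8a. This leaves a 3,5-dioxygenated benzyne (ring A) and an (S)-β-oxido N,N-dimethylamide that already carries ring B with its chromene ring.
- Feature used: ring A is a phloroglucinol ring, so its C8a–C4a edge can be an aryne. The oxygen on C5, next to C4a, sends the C2 oxygen to C8a and leaves the carbanion on C4a, six atoms from the C4 carbonyl.
- Forward order: chromene ring on ring B (propargyl ether Claisen rearrangement on a salicylate), then C3–C4 from N,N-dimethylacetamide, then the stereocentre, then ring C (O1–C8a, then C4–C4a) in one aryne annulation, then deprotection.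
- Stereochemistry: the only centre, C2 (S), comes from asymmetric transfer hydrogenation of the β-keto amide. Its C–O bond is never broken afterwards, and C4 stays a hemiaminal alkoxide until the quench, so base never meets the free flavanone.
- Helpers: O–SiMe3 (latent alkoxide), NMe2 (masks the ketone) and SiMe3/OTf (aryne) are all lost in the key step. The aryne precursor is made in five steps from 5-bromoresorcinol.

Key step: step 12

Remark on the chemistry: C2 of the target is (S) (O1 > C1′ > C3 > H). The same ranking holds at the carbinol carbon of 10, so (S) in 10 maps onto (S) in the target with no inversion step.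

**Route**

Step 1
Reactants: 1 methyl 2,4-dihydroxybenzoate
Product: 2 methyl 2-hydroxy-4-(methoxymethoxy)benzoate
Conditions: MOMCl, K2CO3, acetone, 0 °C → rt
Reagents that add atoms: chloromethyl methyl ether (MOMCl), COCCl
Why: The 2-OH is held in a hydrogen bond to the ester carbonyl, so Williamson-type O-alkylation should take place at the free 4-OH only.

Step 2
Reactants: 2 methyl 2-hydroxy-4-(methoxymethoxy)benzoate; 3 3-chloro-3-methylbut-1-yne
Product: 4 methyl 4-(methoxymethoxy)-2-[(2-methylbut-3-yn-2-yl)oxy]benzoate
Conditions: CuCl2·2H2O (0.5 mol %), DBU, MeCN, 0 °C → rt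
Reagents that add atoms: none
Why: Copper-catalysed propargylic substitution through a copper acetylide/allenylidene should etherify the hydrogen-bonded phenol with the tertiary chloride, where a plain SN2 reaction cannot work.

Step 3
Reactants: 4 methyl 4-(methoxymethoxy)-2-[(2-methylbut-3-yn-2-yl)oxy]benzoate
Product: 6 methyl 5-(methoxymethoxy)-2,2-dimethyl-2H-chromene-8-carboxylate, via ortho-allenylphenol 5 (not isolated)
Conditions: PhNEt2, 180 °C
Reagents that add atoms: none
Why: Aromatic propargyl Claisen rearrangement to the only free ortho position (C3), followed by 1,5-hydrogen shift and oxa-6π electrocyclisation, should give the 2,2-dimethylchromene with its ring oxygen next to the ester-bearing carbon, the regiochemistry being fixed by the position of the ether oxygen.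

Step 4
Reactants: 6 methyl 5-(methoxymethoxy)-2,2-dimethyl-2H-chromene-8-carboxylate; 7 N,N-dimethylacetamide
Product: 9 3-[5-(methoxymethoxy)-2,2-dimethyl-2H-chromen-8-yl]-N,N-dimethyl-3-oxopropanamide, via lithium enolate of N,N-dimethylacetamide 8 (not isolated)
Conditions: lithium diisopropylamide (2.5 equiv), THF, −78 °C; then 6, −78 → 0 °C; aq. NH4Cl
Reagents that add atoms: none
Why: Crossed Claisen condensation of the amide enolate with the non-enolisable aryl ester should stop at the β-keto amide, because the product is held as its stabilised enolate until the quench.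

Step 5
Reactants: 9 3-[5-(methoxymethoxy)-2,2-dimethyl-2H-chromen-8-yl]-N,N-dimethyl-3-oxopropanamide
Product: 10 (3S)-3-hydroxy-3-[5-(methoxymethoxy)-2,2-dimethyl-2H-chromen-8-yl]-N,N-dimethylpropanamide
Conditions: RuCl[(S,S)-TsDPEN](p-cymene) (1 mol %), HCO2H/Et3N (5:2), DMF, 30 °C
Reagents that add atoms: none
Why: Noyori asymmetric transfer hydrogenation with the (S,S)-ligand should deliver hydride to the aryl ketone face that gives the (S)-carbinol (the same sense as acetophenone to (S)-1-phenylethanol, aryl outranking CH2 in both), and the outer-sphere hydride transfer leaves the chromene alkene untouched.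

Step 6
Reactants: 10 (3S)-3-hydroxy-3-[5-(methoxymethoxy)-2,2-dimethyl-2H-chromen-8-yl]-N,N-dimethylpropanamide
Product: 11 (3S)-3-[5-(methoxymethoxy)-2,2-dimethyl-2H-chromen-8-yl]-N,N-dimethyl-3-[(trimethylsilyl)oxy]propanamide
Conditions: TMSCl, imidazole, CH2Cl2, 0 °C
Reagents that add atoms: chlorotrimethylsilane (TMSCl), C[Si](C)(C)Cl
Why: Standard O-silylation without touching the stereocentre should give a silyl ether that serves in step 12 as an alkoxide source free of any O–H proton.

Step 7
Reactants: 12 5-bromobenzene-1,3-diol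
Product: 13 1-bromo-3,5-bis(methoxymethoxy)benzene
Conditions: MOMCl, i-Pr2NEt, CH2Cl2, 0 °C → rt
Reagents that add atoms: chloromethyl methyl ether (MOMCl), COCCl
Why: Standard acetal protection of both phenols gives ethers that should survive organolithium, hydroxide and fluoride.

Step 8
Reactants: 13 1-bromo-3,5-bis(methoxymethoxy)benzene
Product: 14 3,5-bis(methoxymethoxy)phenol
Conditions: Pd2(dba)3 (1 mol %), t-BuXPhos (4 mol %), KOH, 1,4-dioxane/H2O, 100 °C; then pH 6 buffer
Reagents that add atoms: potassium hydroxide, [K+].[OH-]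
Why: Buchwald–Hartwig-type hydroxylation (oxidative addition of zerovalent palladium into C–Br, hydroxide exchange, C–O reductive elimination promoted by the bulky biaryl phosphine) should turn the bromide into the phenol, the MOM ethers being inert to hot aqueous KOH.

Step 9
Reactants: 14 3,5-bis(methoxymethoxy)phenol
Product: 15 3,5-bis(methoxymethoxy)phenyl N-(propan-2-yl)carbamate
Conditions: i-PrNCO, Et3N (cat.), CH2Cl2, rt
Reagents that add atoms: isopropyl isocyanate, CC(C)N=C=O
Why: Addition of the phenol to the isocyanate should give an N–H carbamate that is a strong ortho-director and can later be removed under mild base.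

Step 10
Reactants: 15 3,5-bis(methoxymethoxy)phenyl N-(propan-2-yl)carbamate
Product: 19 3,5-bis(methoxymethoxy)-2-(trimethylsilyl)phenyl N-(propan-2-yl)carbamate, via N-silyl carbamate 16 (not isolated), via ortho-lithiated N-silyl carbamate 17 (not isolated), via C,N-bis(trimethylsilyl) carbamate 18 (not isolated)
Conditions: TMSOTf, TMEDA, Et2O, 0 °C → rt; n-BuLi, TMEDA, −78 °C; TMSCl, −78 °C → rt; aq. NH4Cl
Reagents that add atoms: chlorotrimethylsilane (TMSCl), C[Si](C)(C)Cl
Why: Directed ortho-metalation after in-situ N-silylation should occur at −78 °C at C2, between the O-carbamate (the strongest director) and the neighbouring OMOM group, and not at C4 between two OMOM groups, and the aryllithium is silylated before any anionic Fries shift.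

Step 11
Reactants: 19 3,5-bis(methoxymethoxy)-2-(trimethylsilyl)phenyl N-(propan-2-yl)carbamate
Product: 21 3,5-bis(methoxymethoxy)-2-(trimethylsilyl)phenyl trifluoromethanesulfonate, via free phenol 20 (not isolated)
Conditions: DBU, Et2NH, MeCN, 40 °C; then PhNTf2, rt
Reagents that add atoms: N-phenylbis(trifluoromethanesulfonimide) (PhNTf2), O=S(=O)(N(c1ccccc1)S(=O)(=O)C(F)(F)F)C(F)(F)F
Why: E1cB cleavage of the N–H carbamate (the isocyanate being scavenged by Et2NH) should free the phenoxide, which is triflated in the same flask to give the ortho-silylaryl triflate aryne precursor.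

Step 12
Reactants: 11 (3S)-3-[5-(methoxymethoxy)-2,2-dimethyl-2H-chromen-8-yl]-N,N-dimethyl-3-[(trimethylsilyl)oxy]propanamide; 21 3,5-bis(methoxymethoxy)-2-(trimethylsilyl)phenyl trifluoromethanesulfonate
Product: 26 (2S)-5,7-bis(methoxymethoxy)-2-[5-(methoxymethoxy)-2,2-dimethyl-2H-chromen-8-yl]-2,3-dihydro-4H-chromen-4-one, via potassium alkoxide 22 (not isolated), via 3,5-bis(methoxymethoxy)benzyne 23 (not isolated), via aryl anion 24 (not isolated), via hemiaminal alkoxide 25 (not isolated)
Conditions: KF, 18-crown-6, THF, −20 → 0 °C, 21 (1.4 equiv) added slowly; then AcOH, −20 °C; pH 5 buffer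
Reagents that add atoms: none
Why: Proposed new method: fluoride removes the O-silyl group of 11 to give alkoxide 22 in a proton-free medium and, by 1,2-elimination of Me3SiF and triflate from 21, aryne 23; the alkoxide oxygen should add to the aryne carbon remote from the neighbouring OMOM group (the future C8a), so that carbanion 24 sits on the carbon flanked by that OMOM group (the future C4a), and this carbanion attacks the amide carbonyl six atoms away to form the C4–C4a bond. The closest known reaction types are the fluoride-induced annulation of arynes by salicylates or anthranilates to xanthones and acridones (heteroatom addition, then intramolecular acylation by the new aryl anion) and the insertion of arynes into the N–C(O) bond of β-lactams; what is new is an aliphatic β-oxido amide as the partner. Ring C closes by 6-exo-trig addition of the aryl anion to the carbonyl. No lasting stereocentre is created (C4 of 25 is lost on collapse), and C2 should keep its (S) configuration because its C–O bond is never broken and because the carbonyl stays masked as hemiaminal alkoxide 25, which has no acidic C3–H and cannot open by β-elimination, until the cold acidic quench. The step needs regioselective addition to the aryne, secured by the oxygen substituent next to one aryne carbon, and acylation in preference to protonation or loss of aryloxide, secured by the absence of any O–H (silyl ether as alkoxide source), by slow addition of 21 and by the low temperature.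

Step 13
Reactants: 26 (2S)-5,7-bis(methoxymethoxy)-2-[5-(methoxymethoxy)-2,2-dimethyl-2H-chromen-8-yl]-2,3-dihydro-4H-chromen-4-one
Product: 27 sanggenone H, (2S)-5,7-dihydroxy-2-(5-hydroxy-2,2-dimethyl-2H-chromen-8-yl)-2,3-dihydro-4H-chromen-4-one
Conditions: aq. HCl (3 M), MeOH, 40 °C; NaHCO3 quench
Reagents that add atoms: none
Why: Acid-catalysed transacetalisation of the three phenolic MOM ethers with methanol should free the phenols under conditions mild enough for the chromene and, with no base present, for the C2 centre.

**Compound list**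
1 | methyl 2,4-dihydroxybenzoate | COC(=O)c1ccc(O)cc1O | starting material
2 | methyl 2-hydroxy-4-(methoxymethoxy)benzoate | COCOc1ccc(C(=O)OC)c(O)c1 | intermediate
3 | 3-chloro-3-methylbut-1-yne | CC(C)(Cl)C#C | starting material
4 | methyl 4-(methoxymethoxy)-2-[(2-methylbut-3-yn-2-yl)oxy]benzoate | COCOc1ccc(C(=O)OC)c(OC(C)(C)C#C)c1 | intermediate
5 | methyl 2-hydroxy-4-(methoxymethoxy)-3-(3-methylbuta-1,2-dien-1-yl)benzoate | COCOc1ccc(C(=O)OC)c(O)c1C=C=C(C)C | intermediate
6 | methyl 5-(methoxymethoxy)-2,2-dimethyl-2H-chromene-8-carboxylate | COCOc1ccc(C(=O)OC)c2OC(C)(C)C=Cc12 | intermediate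
7 | N,N-dimethylacetamide | CC(=O)N(C)C | starting material
8 | lithium enolate of N,N-dimethylacetamide | [Li]OC(=C)N(C)C | intermediate
9 | 3-[5-(methoxymethoxy)-2,2-dimethyl-2H-chromen-8-yl]-N,N-dimethyl-3-oxopropanamide | CC1(C)C=Cc2c(OCOC)ccc(C(=O)CC(=O)N(C)C)c2O1 | intermediate
10 | (3S)-3-hydroxy-3-[5-(methoxymethoxy)-2,2-dimethyl-2H-chromen-8-yl]-N,N-dimethylpropanamide | CC1(C)C=Cc2c(OCOC)ccc([C@@H](O)CC(=O)N(C)C)c2O1 | intermediate
11 | (3S)-3-[5-(methoxymethoxy)-2,2-dimethyl-2H-chromen-8-yl]-N,N-dimethyl-3-[(trimethylsilyl)oxy]propanamide | CC1(C)C=Cc2c(OCOC)ccc([C@@H](O[Si](C)(C)C)CC(=O)N(C)C)c2O1 | intermediate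
12 | 5-bromobenzene-1,3-diol | Oc1cc(O)cc(Br)c1 | starting material
13 | 1-bromo-3,5-bis(methoxymethoxy)benzene | COCOc1cc(Br)cc(OCOC)c1 | intermediate
14 | 3,5-bis(methoxymethoxy)phenol | COCOc1cc(O)cc(OCOC)c1 | intermediate
15 | 3,5-bis(methoxymethoxy)phenyl N-(propan-2-yl)carbamate | CC(C)NC(=O)Oc1cc(OCOC)cc(OCOC)c1 | intermediate
16 | 3,5-bis(methoxymethoxy)phenyl N-(propan-2-yl)-N-(trimethylsilyl)carbamate | CC(C)N([Si](C)(C)C)C(=O)Oc1cc(OCOC)cc(OCOC)c1 | intermediate
17 | 2-lithio-3,5-bis(methoxymethoxy)phenyl N-(propan-2-yl)-N-(trimethylsilyl)carbamate | CC(C)N([Si](C)(C)C)C(=O)Oc1cc(OCOC)cc(OCOC)c1[Li] | intermediate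
18 | 3,5-bis(methoxymethoxy)-2-(trimethylsilyl)phenyl N-(propan-2-yl)-N-(trimethylsilyl)carbamate | CC(C)N([Si](C)(C)C)C(=O)Oc1cc(OCOC)cc(OCOC)c1[Si](C)(C)C | intermediate
19 | 3,5-bis(methoxymethoxy)-2-(trimethylsilyl)phenyl N-(propan-2-yl)carbamate | CC(C)NC(=O)Oc1cc(OCOC)cc(OCOC)c1[Si](C)(C)C | intermediate
20 | 3,5-bis(methoxymethoxy)-2-(trimethylsilyl)phenol | COCOc1cc(O)c([Si](C)(C)C)c(OCOC)c1 | intermediate
21 | 3,5-bis(methoxymethoxy)-2-(trimethylsilyl)phenyl trifluoromethanesulfonate | COCOc1cc(OS(=O)(=O)C(F)(F)F)c([Si](C)(C)C)c(OCOC)c1 | intermediate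
22 | potassium (1S)-3-(dimethylamino)-1-[5-(methoxymethoxy)-2,2-dimethyl-2H-chromen-8-yl]-3-oxopropan-1-olate | CC1(C)C=Cc2c(OCOC)ccc([C@@H]([O-])CC(=O)N(C)C)c2O1.[K+] | intermediate
23 | 3,5-bis(methoxymethoxy)benzyne (1,2-didehydro-3,5-bis(methoxymethoxy)benzene) | C1#CC(OCOC)=CC(OCOC)=C1 | intermediate
24 | potassium 2-{(1S)-3-(dimethylamino)-1-[5-(methoxymethoxy)-2,2-dimethyl-2H-chromen-8-yl]-3-oxopropoxy}-4,6-bis(methoxymethoxy)benzen-1-ide | CC1(C)C=Cc2c(OCOC)ccc([C@H](CC(=O)N(C)C)OC3=[C-]C(OCOC)=CC(OCOC)=C3)c2O1.[K+] | intermediate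
25 | potassium (2S)-4-(dimethylamino)-5,7-bis(methoxymethoxy)-2-[5-(methoxymethoxy)-2,2-dimethyl-2H-chromen-8-yl]-3,4-dihydro-2H-chromen-4-olate (either configuration at C4) | CC1(C)C=Cc2c(OCOC)ccc([C@@H]3CC([O-])(N(C)C)c4c(OCOC)cc(OCOC)cc4O3)c2O1.[K+] | intermediate
26 | (2S)-5,7-bis(methoxymethoxy)-2-[5-(methoxymethoxy)-2,2-dimethyl-2H-chromen-8-yl]-2,3-dihydro-4H-chromen-4-one | CC1(C)C=Cc2c(OCOC)ccc([C@@H]3CC(=O)c4c(OCOC)cc(OCOC)cc4O3)c2O1 | intermediate
27 | sanggenone H, (2S)-5,7-dihydroxy-2-(5-hydroxy-2,2-dimethyl-2H-chromen-8-yl)-2,3-dihydro-4H-chromen-4-one | CC1(C)C=Cc2c(O)ccc([C@@H]3CC(=O)c4c(O)cc(O)cc4O3)c2O1 | target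

**Step count**
Total: 13 steps. Longest linear sequence: 8 steps (steps 1–6, 12, 13); the aryne branch (steps 7–11) joins at step 12.

**Steps most likely to fail**

Step 12. What may go wrong: protonation of the aryl anion, or base-induced β-elimination of silyloxide or aryloxide, may outrun the 6-exo acylation; the alkoxide may also add too slowly to the aryne. The fallback sets out from alcohol 10 (with aryne precursor 21) and splits the event into two known reactions. O–H insertion of the free secondary alcohol into the aryne (KF, 18-crown-6, THF, −20 °C) should give, with retention because the carbinol C–O bond is untouched, the aryl ether amide F1. Electrophilic amide activation (Tf2O, 2-fluoropyridine, CH2Cl2, −78 → 0 °C) should then let the phloroglucinol ring attack the amidinium carbon at a position ortho to the ether oxygen (intramolecular Vilsmeier–Haack-type acylation; the two ortho positions are equivalent) to give the cyclic iminium triflate F2. Hydrolysis with aq. NaHCO3 returns to the route at 26.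

Step 13. What may go wrong: acid may ionise the C2–O1 bond (the benzylic cation is stabilised by the ortho and para oxygens of ring B), with loss of configuration or ring opening, or may add to the chromene alkene. The fallback sets out from 26 and avoids Brønsted acid. Base-buffered trans-silylation (TMSOTf, 2,2′-bipyridyl, CH2Cl2, 0 °C), in which the bipyridyl carries off each CH2OMe group as a pyridinium salt, should convert the aryl MOM ethers into the tris(trimethylsilyl) ether F3. Neutral hydrolysis (H2O, THF, rt) returns to the route at 27.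

Step 5. What may go wrong: hydride transfer to the electron-rich, ortho-alkoxy aryl ketone may be slow or incomplete, or the benzylic alcohol may ionise in the formic acid medium, with erosion of enantiomeric purity. The fallback sets out from ester 6 and sets the centre by an auxiliary-controlled aldol reaction. Reduction (i-Bu2AlH, CH2Cl2, −78 °C) should give the benzylic alcohol F4, and oxidation (MnO2, CH2Cl2, rt) the aldehyde F5. A Nagao acetate aldol reaction with (4R)-3-acetyl-4-(propan-2-yl)-1,3-thiazolidine-2-thione (Sn(OTf)2, N-ethylpiperidine, CH2Cl2, −78 °C) should give the aldol adduct F6; the chelated Zimmerman–Traxler chair, with the aldehyde on the enolate face away from the isopropyl group, is expected to give the (S)-carbinol, and the minor diastereomer is removable on silica. Aminolysis (Me2NH, THF, 0 °C) releases the auxiliary and returns to the route at 10.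

**Further compounds**
F1 | step 12 | (3S)-3-[3,5-bis(methoxymethoxy)phenoxy]-3-[5-(methoxymethoxy)-2,2-dimethyl-2H-chromen-8-yl]-N,N-dimethylpropanamide | CC1(C)C=Cc2c(OCOC)ccc([C@H](CC(=O)N(C)C)Oc3cc(OCOC)cc(OCOC)c3)c2O1
F2 | step 12 | N-{(2S)-5,7-bis(methoxymethoxy)-2-[5-(methoxymethoxy)-2,2-dimethyl-2H-chromen-8-yl]-2,3-dihydro-4H-chromen-4-ylidene}-N-methylmethanaminium trifluoromethanesulfonate | CC1(C)C=Cc2c(OCOC)ccc([C@@H]3CC(=[N+](C)C)c4c(OCOC)cc(OCOC)cc4O3)c2O1.[O-]S(=O)(=O)C(F)(F)F
F3 | step 13 | (2S)-2-{2,2-dimethyl-5-[(trimethylsilyl)oxy]-2H-chromen-8-yl}-5,7-bis[(trimethylsilyl)oxy]-2,3-dihydro-4H-chromen-4-one | CC1(C)C=Cc2c(O[Si](C)(C)C)ccc([C@@H]3CC(=O)c4c(O[Si](C)(C)C)cc(O[Si](C)(C)C)cc4O3)c2O1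
F4 | step 5 | [5-(methoxymethoxy)-2,2-dimethyl-2H-chromen-8-yl]methanol | CC1(C)C=Cc2c(OCOC)ccc(CO)c2O1
F5 | step 5 | 5-(methoxymethoxy)-2,2-dimethyl-2H-chromene-8-carbaldehyde | CC1(C)C=Cc2c(OCOC)ccc(C=O)c2O1
F6 | step 5 | (3S)-3-hydroxy-3-[5-(methoxymethoxy)-2,2-dimethyl-2H-chromen-8-yl]-1-[(4R)-4-(propan-2-yl)-2-sulfanylidene-1,3-thiazolidin-3-yl]propan-1-one | CC1(C)C=Cc2c(OCOC)ccc([C@@H](O)CC(=O)N3[C@H](C(C)C)CSC3=S)c2O1
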